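**Plan**

- Locants are those of the target: its 22 carbons are numbered as they occur in the SMILES string (C1 = isopropenyl CH2, C4 = isopropenyl-bearing CH, C6 and C11 = the two quaternary carbons, C16 = benzylic CH, C17–C22 = arene).
- Retrosynthetic cuts, in order: C13=C15 (ring-closing metathesis), C11–C12 (methallylation), C11–C22 (palladium enolate arylation), C4–C8 (intramolecular Michael addition), C5–C6 (enolate alkylation), C6–C16 (iridium allylic alkylation); isopropenyl from acetyl, hydroquinone from its dimethyl ether.
- Forward: the cyclohexenone ring C6–C11 is bought; the two-carbon bridge C5–C4 makes the bicyclo[3.2.1]octane, the indane five-membered ring is closed next, and metathesis adds the cyclohexene last.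
- Stereochemistry: C16 from the chiral iridium catalyst; C6 by allylic-strain-controlled alkylation next to C16; C8 by the geometry of bridging; C4 by equilibration to exo; C11 by the cis fusion of the indane to the diketone ring.
- Enabling feature: the cyclohexene holding the only ring alkene, C13=C15, is a three-carbon bridge over C11 and C16, the 1,3-related carbons of the indane five-membered ring (C6, C11, C22, C17, C16); a methallyl arm on C11 and a vinyl arm on C16, held cis on that ring, can therefore be joined.

Key step: step 15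

Remark: the antipode of the phosphoramidite ligand in step 6 is taken to be the one that gives the (S) benzylic centre; the route was redesigned before the key step because a two-carbon bridging of a cyclohexanone enolate is geometrically disfavoured, so the bridge is closed instead by a Michael addition onto a transposed enone.

**Step 1**
Reactants: 1 2-bromo-1,4-dimethoxybenzene
Product: 3 2-bromo-3,6-dimethoxybenzaldehyde, via aryllithium 2 (not isolated)
Conditions: LiN(iPr)2, THF, −78 °C; DMF, −78 to 0 °C; aq. NH4Cl
Reagents that add atoms: N,N-dimethylformamide, CN(C)C=O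
Why: Directed ortho-lithiation removes the ring hydrogen flanked by bromine and methoxy, the most acidic one, and the lithio species 2 is stable at −78 °C, so formylation should place the aldehyde between Br and OMe.

**Step 2**
Reactants: 3 2-bromo-3,6-dimethoxybenzaldehyde
Product: 4 ethyl (2E)-3-(2-bromo-3,6-dimethoxyphenyl)prop-2-enoate
Conditions: (EtO)2P(O)CH2CO2Et, NaH, THF, 0 °C to rt
Reagents that add atoms: triethyl phosphonoacetate, CCOC(=O)CP(=O)(OCC)OCC
Why: Horner–Wadsworth–Emmons olefination of an aromatic aldehyde with a stabilised phosphonate anion reliably gives the (E)-cinnamate.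

**Step 3**
Reactants: 4 ethyl (2E)-3-(2-bromo-3,6-dimethoxyphenyl)prop-2-enoate
Product: 5 (2E)-3-(2-bromo-3,6-dimethoxyphenyl)prop-2-en-1-ol
Conditions: iBu2AlH (2.5 equiv), CH2Cl2, −78 to 0 °C; aq. KNaC4H4O6
Reagents that add atoms: none
Why: Hydride reduction of the conjugated ester with iBu2AlH proceeds 1,2 to the allylic alcohol and leaves the aryl bromide alone.

**Step 4**
Reactants: 5 (2E)-3-(2-bromo-3,6-dimethoxyphenyl)prop-2-en-1-ol
Product: 6 (2E)-3-(2-bromo-3,6-dimethoxyphenyl)prop-2-en-1-yl methyl carbonate
Conditions: ClCO2Me, pyridine, CH2Cl2, 0 °C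
Reagents that add atoms: methyl chloroformate, COC(=O)Cl
Why: Acylation of the primary allylic alcohol with a chloroformate gives the carbonate leaving group needed for iridium allylic substitution.

**Step 5**
Reactants: 7 1,4-dioxaspiro[4.5]dec-6-en-8-one (commercial)
Product: 8 (1,4-dioxaspiro[4.5]deca-6,8-dien-8-yloxy)trimethylsilane
Conditions: Me3SiOTf, Et3N, CH2Cl2, 0 °C
Reagents that add atoms: trimethylsilyl trifluoromethanesulfonate, C[Si](C)(C)OS(=O)(=O)C(F)(F)F
Why: Soft enolisation with O-silylation can only occur at the α′-carbon because the γ-carbon is the ketal carbon, so the cross-conjugated 2-silyloxy diene is the single possible enol ether.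

**Step 6**
Reactants: 8 (1,4-dioxaspiro[4.5]deca-6,8-dien-8-yloxy)trimethylsilane; 6 (2E)-3-(2-bromo-3,6-dimethoxyphenyl)prop-2-en-1-yl methyl carbonate
Product: 9 9-[(1S)-1-(2-bromo-3,6-dimethoxyphenyl)prop-2-en-1-yl]-1,4-dioxaspiro[4.5]dec-6-en-8-one (both epimers at ring C9)
Conditions: [Ir(cod)Cl]2 (2 mol%), O,O′-(1,1′-binaphthalene-2,2′-diyl) N,N-bis(1-phenylethyl)phosphoramidite (4 mol%, antipode per remark, pre-activated with n-PrNH2), KF, 18-crown-6, THF, 35 °C
Reagents that add atoms: none
Why: Iridium-catalysed asymmetric allylic alkylation of the fluoride-released enone α′-enolate should direct the nucleophile to the aryl-bearing allyl terminus, giving the branched product with the benzylic centre (C16) set (S) by the catalyst, while the adjacent ring CH forms as a mixture that step 7 erases.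

**Step 7**
Reactants: 9 9-[(1S)-1-(2-bromo-3,6-dimethoxyphenyl)prop-2-en-1-yl]-1,4-dioxaspiro[4.5]dec-6-en-8-one; 10 2-(2-bromoethyl)-2-methyl-1,3-dioxolane (commercial)
Product: 12 (9R)-9-[(1S)-1-(2-bromo-3,6-dimethoxyphenyl)prop-2-en-1-yl]-9-[2-(2-methyl-1,3-dioxolan-2-yl)ethyl]-1,4-dioxaspiro[4.5]dec-6-en-8-one, via potassium enolate 11 (not isolated)
Conditions: KN(SiMe3)2, THF/DMPU, −78 °C; 10, Bu4NI (10 mol%), −78 to 0 °C
Reagents that add atoms: none
Why: Enolate alkylation at the only enolisable carbon: in tetrasubstituted enolate 11 allylic 1,3-strain should hold the benzylic hydrogen in the enolate plane next to oxygen, the di-ortho-substituted aryl group then shields one face, and the halide is expected to enter on the vinyl side, setting quaternary C6 (R) in the relation to C16 that the target needs.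

**Step 8**
Reactants: 12 (9R)-9-[(1S)-1-(2-bromo-3,6-dimethoxyphenyl)prop-2-en-1-yl]-9-[2-(2-methyl-1,3-dioxolan-2-yl)ethyl]-1,4-dioxaspiro[4.5]dec-6-en-8-one
Product: 13 (9R)-9-[(1S)-1-(2-bromo-3,6-dimethoxyphenyl)prop-2-en-1-yl]-9-[2-(2-methyl-1,3-dioxolan-2-yl)ethyl]-1,4-dioxaspiro[4.5]dec-6-en-8-ol (carbinol epimers)
Conditions: NaBH4, CeCl3·7H2O, MeOH, 0 °C
Reagents that add atoms: none
Why: Luche 1,2-reduction converts the enone carbonyl (C7) into an allylic carbinol, so that after ketal opening the remaining carbonyl (C10) activates the alkene carbon next to the carbinol (C8) and not the other one; either carbinol epimer serves.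

**Step 9**
Reactants: 13 the allylic alcohol from step 8
Product: 14 tert-butyldimethylsilyl ether of 13
Conditions: tBuMe2SiOTf, 2,6-lutidine, CH2Cl2, −78 to 0 °C
Reagents that add atoms: tert-butyldimethylsilyl trifluoromethanesulfonate, CC(C)(C)[Si](C)(C)OS(=O)(=O)C(F)(F)F
Why: Silylation of the hindered secondary alcohol with a silyl triflate protects the γ-oxygenated enone of step 10 from base-induced isomerisation to a 1,4-diketone.

**Step 10**
Reactants: 14 tert-butyldimethylsilyl ether of 13
Product: 16 6-exo-acetyl-1-[(1S)-1-(2-bromo-3,6-dimethoxyphenyl)prop-2-en-1-yl]-8-(tert-butyldimethylsilyloxy)bicyclo[3.2.1]octan-3-one (bicyclooctane C1 = C6, C5 = C8, C6 = C4, C8 = C7 of the target; silyloxy epimers), via keto enone 15 (not isolated)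
Conditions: TsOH·H2O (0.2 equiv), THF/H2O, 45 °C; then KOC(CH3)3 (0.3 equiv), THF/t-BuOH, 0 °C to rt
Reagents that add atoms: water, O
Why: Acid hydrolysis of both dioxolanes followed by an intramolecular Michael addition (5-exo-trig): in 15 the only electrophilic alkene carbon is C8, the axial oxobutyl chain on C6 lies above it, and its more substituted enolate should close the C4–C8 bond, which fixes bridgehead C8 by geometry and leaves C4 epimerisable toward the exo acetyl isomer.

**Step 11**
Reactants: 16 the bicyclic silyl ether from step 10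
Product: 17 6-exo-acetyl-1-[(1S)-1-(2-bromo-3,6-dimethoxyphenyl)prop-2-en-1-yl]-8-hydroxybicyclo[3.2.1]octan-3-one (carbinol epimers)
Conditions: HF·pyridine, THF, 0 °C to rt
Reagents that add atoms: none
Why: Acidic fluoride cleaves the silyl ether without exposing the diketone to base.

**Step 12**
Reactants: 17 the bicyclic carbinol from step 11
Product: 18 6-exo-acetyl-1-[(1S)-1-(2-bromo-3,6-dimethoxyphenyl)prop-2-en-1-yl]bicyclo[3.2.1]octane-3,8-dione
Conditions: Dess–Martin periodinane, CH2Cl2, rt
Reagents that add atoms: none
Why: Dess–Martin oxidation of the bridging carbinol gives the non-enolisable bridging ketone and removes the carbinol stereocentre, so the epimers converge.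

**Step 13**
Reactants: 18 the triketone aryl bromide from step 12
Product: 19 cis-fused indane triketone: 18 with the former C–Br carbon (C22) bonded to C11, closing the five-membered ring C6–C11–C22–C17–C16; C11–H and the C16 vinyl group on the same face
Conditions: Pd2(dba)3 (2.5 mol%), 2-dicyclohexylphosphino-2′,4′,6′-triisopropylbiphenyl (10 mol%), K3PO4, toluene, 90 °C
Reagents that add atoms: none
Why: Palladium-catalysed intramolecular ketone α-arylation: after oxidative addition into C–Br only the enolate carbon C11 can reach palladium through a six-membered palladacycle, so reductive elimination should close the five-membered ring with a cis fusion, the new C11–H being epimerisable toward that fusion and C4 toward exo under the phosphate base.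

**Step 14**
Reactants: 19 the cis-fused indane triketone; 20 3-bromo-2-methylpropene
Product: 21 ring-closing precursor: 19 with a 2-methylprop-2-enyl group in place of C11–H, cis to the C16 vinyl group (methyl ketone, bis(methyl ether))
Conditions: Cs2CO3, 20, DMF, 0 °C to rt
Reagents that add atoms: none
Why: Alkylation of the most acidic site, the α-aryl ketone, through its caesium enolate should occur on carbon on the face that keeps the five/six ring fusion cis (the trans-fused alternative is highly strained), which places the methallyl group on the same face as the vinyl group and creates quaternary C11.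

**Step 15**
Reactants: 21 the ring-closing precursor
Product: 22 pentacyclic methyl ketone, bis(methyl ether), with the bridging 3-methylcyclohexene (C13=C15) closed
Conditions: second-generation Hoveyda–Grubbs catalyst RuCl2(H2IMes)(=CH-C6H4-2-OiPr) (10 mol%), toluene (5 mM), 80 °C, argon sparge
Reagents that add atoms: none
Why: The ruthenium alkylidene is expected to load onto the monosubstituted C16 vinyl group, undergo [2+2] cycloaddition with the 1,1-disubstituted alkene of the C11 methallyl group and cyclorevert with loss of ethene, which is ring-closing olefin metathesis to a trisubstituted cycloalkene, a well-known outcome for vinyl/2-methylallyl pairs in bridged bicycles. The ring closed is the cyclohexene C11–C12–C13=C15–C16–C6, formed as a three-carbon bridge across the 1,3-positions of the indane five-membered ring, so a benzo-fused bicyclo[3.2.1]octene results. No stereocentre is created; the reaction only needs the cis relationship of the two arms installed in steps 7 and 14, and a trans isomer could not cyclise. Chemoselectivity is secured because these are the only two alkenes present, the isopropenyl group still being a methyl ketone (a closure onto a C4 isopropenyl group would in any case be geometrically impossible from the bridgehead). High dilution and removal of ethene should suppress intermolecular metathesis.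

**Step 16**
Reactants: 22 the pentacyclic methyl ketone
Product: 23 target bis(methyl ether) with the isopropenyl group restored
Conditions: Ph3PCH3Br (1.3 equiv), KOC(CH3)3 (1.2 equiv), THF, 0 °C; then 22, 0 °C to rt
Reagents that add atoms: methyltriphenylphosphonium bromide (as its ylide), C[P+](c1ccccc1)(c1ccccc1)c1ccccc1.[Br-]
Why: Wittig methylenation should be selective for the acetyl carbonyl, the only unhindered ketone (the bridging ketone is flanked by a quaternary and a bridgehead carbon, the other ring ketone by quaternary C11), and any base-induced epimerisation at C4 can only return the exo isomer already present.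

**Step 17**
Reactants: 23 the target bis(methyl ether)
Product: 25 CNP0287617.1 (target hydroquinone), via quinone 24 (not isolated)
Conditions: (NH4)2Ce(NO3)6 (2.5 equiv), MeCN/H2O, 0 °C; then aq. Na2S2O4, EtOAc, rt
Reagents that add atoms: water, O
Why: Oxidative demethylation of the para-dimethoxyarene by tetravalent cerium gives p-benzoquinone 24, water supplying the quinone oxygens, and reduction with Na2S2O4 in the same flask gives the hydroquinone without touching ketones or alkenes.

**Compound list**

1 | 2-bromo-1,4-dimethoxybenzene | COc1ccc(OC)c(Br)c1 | starting material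
2 | (2-bromo-3,6-dimethoxyphenyl)lithium | [Li]c1c(OC)ccc(OC)c1Br | intermediate (not isolated)
3 | 2-bromo-3,6-dimethoxybenzaldehyde | O=Cc1c(OC)ccc(OC)c1Br | intermediate
4 | ethyl (2E)-3-(2-bromo-3,6-dimethoxyphenyl)prop-2-enoate | CCOC(=O)/C=C/c1c(OC)ccc(OC)c1Br | intermediate
5 | (2E)-3-(2-bromo-3,6-dimethoxyphenyl)prop-2-en-1-ol | OC/C=C/c1c(OC)ccc(OC)c1Br | intermediate
6 | (2E)-3-(2-bromo-3,6-dimethoxyphenyl)prop-2-en-1-yl methyl carbonate | COC(=O)OC/C=C/c1c(OC)ccc(OC)c1Br | intermediate
7 | 1,4-dioxaspiro[4.5]dec-6-en-8-one | O=C1C=CC2(CC1)OCCO2 | starting material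
8 | (1,4-dioxaspiro[4.5]deca-6,8-dien-8-yloxy)trimethylsilane | C[Si](C)(C)OC1=CCC2(OCCO2)C=C1 | intermediate
9 | 9-[(1S)-1-(2-bromo-3,6-dimethoxyphenyl)prop-2-en-1-yl]-1,4-dioxaspiro[4.5]dec-6-en-8-one (ring C9 epimers) | O=C1C=CC2(OCCO2)CC1[C@H](C=C)c1c(OC)ccc(OC)c1Br | intermediate
10 | 2-(2-bromoethyl)-2-methyl-1,3-dioxolane | CC1(CCBr)OCCO1 | starting material
11 | potassium dienolate of 9 | [K+].[O-]C1=C(CC2(OCCO2)C=C1)[C@H](C=C)c1c(OC)ccc(OC)c1Br | intermediate (not isolated)
12 | (9R)-9-[(1S)-1-(2-bromo-3,6-dimethoxyphenyl)prop-2-en-1-yl]-9-[2-(2-methyl-1,3-dioxolan-2-yl)ethyl]-1,4-dioxaspiro[4.5]dec-6-en-8-one | CC1(CC[C@@]2(CC3(OCCO3)C=CC2=O)[C@H](C=C)c2c(OC)ccc(OC)c2Br)OCCO1 | intermediate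
13 | allylic alcohol from 12 (carbinol epimers) | CC1(CC[C@@]2(CC3(OCCO3)C=CC2O)[C@H](C=C)c2c(OC)ccc(OC)c2Br)OCCO1 | intermediate
14 | tert-butyldimethylsilyl ether of 13 | CC1(CC[C@@]2(CC3(OCCO3)C=CC2O[Si](C)(C)C(C)(C)C)[C@H](C=C)c2c(OC)ccc(OC)c2Br)OCCO1 | intermediate
15 | (5R)-5-[(1S)-1-(2-bromo-3,6-dimethoxyphenyl)prop-2-en-1-yl]-4-(tert-butyldimethylsilyloxy)-5-(3-oxobutyl)cyclohex-2-en-1-one | CC(=O)CC[C@@]1(CC(=O)C=CC1O[Si](C)(C)C(C)(C)C)[C@H](C=C)c1c(OC)ccc(OC)c1Br | intermediate (not isolated)
16 | 6-exo-acetyl-1-[(1S)-1-(2-bromo-3,6-dimethoxyphenyl)prop-2-en-1-yl]-8-(tert-butyldimethylsilyloxy)bicyclo[3.2.1]octan-3-one | CC(=O)[C@H]1C[C@]2(C(O[Si](C)(C)C(C)(C)C)[C@@H]1CC(=O)C2)[C@H](C=C)c1c(OC)ccc(OC)c1Br | intermediate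
17 | 6-exo-acetyl-1-[(1S)-1-(2-bromo-3,6-dimethoxyphenyl)prop-2-en-1-yl]-8-hydroxybicyclo[3.2.1]octan-3-one | CC(=O)[C@H]1C[C@]2(C(O)[C@@H]1CC(=O)C2)[C@H](C=C)c1c(OC)ccc(OC)c1Br | intermediate
18 | 6-exo-acetyl-1-[(1S)-1-(2-bromo-3,6-dimethoxyphenyl)prop-2-en-1-yl]bicyclo[3.2.1]octane-3,8-dione | CC(=O)[C@H]1C[C@]2(C(=O)[C@@H]1CC(=O)C2)[C@H](C=C)c1c(OC)ccc(OC)c1Br | intermediate
19 | cis-fused 4,7-dimethoxyindane triketone with C11–H and C16 vinyl | CC(=O)[C@H]1C[C@@]23C(=O)[C@@H]1CC(=O)[C@@H]2c1c(OC)ccc(OC)c1[C@H]3C=C | intermediate
20 | 3-bromo-2-methylpropene | C=C(C)CBr | starting material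
21 | ring-closing precursor with C11 methallyl and C16 vinyl cis, methyl ketone, bis(methyl ether) | CC(=O)[C@H]1C[C@@]23C(=O)[C@@H]1CC(=O)[C@]2(CC(C)=C)c1c(OC)ccc(OC)c1[C@H]3C=C | intermediate
22 | pentacyclic methyl ketone, bis(methyl ether) | CC(=O)[C@H]1C[C@@]23C(=O)[C@@H]1CC(=O)[C@@]21CC(C)=C[C@@H]3c2c(OC)ccc(OC)c21 | intermediate
23 | target bis(methyl ether) | C=C(C)[C@H]1C[C@@]23C(=O)[C@@H]1CC(=O)[C@@]21CC(C)=C[C@@H]3c2c(OC)ccc(OC)c21 | intermediate
24 | p-benzoquinone corresponding to the target | C=C(C)[C@H]1C[C@@]23C(=O)[C@@H]1CC(=O)[C@@]21CC(C)=C[C@@H]3C2=C1C(=O)C=CC2=O | intermediate (not isolated)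
25 | CNP0287617.1 | C=C(C)[C@H]1C[C@@]23C(=O)[C@@H]1CC(=O)[C@@]21CC(C)=C[C@@H]3c2c(O)ccc(O)c21 | target

**Totals and risks**

Total step count: 17. Longest linear sequence: 16 steps (steps 1–4 and 6–17, from 2-bromo-1,4-dimethoxybenzene); the branch from 7 contributes step 5.

Steps most likely to fail:

1. Step 7. The hindered potassium enolate may alkylate slowly on carbon, may eliminate HBr from the primary bromide instead, or may discriminate its two faces poorly. Fallback: invert the order of the two substitutions at C6. Starting from 7, alkylation of its lithium α′-enolate (LiN(iPr)2, THF/DMPU) with 10 should give the racemic mono-alkylated enone F1; soft enolisation (Me3SiOTf, Et3N) gives the tetrasubstituted silyl dienol ether F2; the iridium-catalysed allylation of step 6 with carbonate 6 would then form the quaternary and the benzylic centre together under catalyst control and return to the route at 12.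

2. Step 6. The di-ortho-substituted cinnamyl carbonate may ionise slowly on iridium or lose branched selectivity and enantioselectivity. Fallback: set C16 by conjugate addition. Starting from 3, aldol condensation with commercial 1,4-dioxaspiro[4.5]decan-8-one gives the (E)-benzylidene ketone F3; a Hayashi–Miyaura 1,4-addition of K[CH2=CHBF3] with [RhCl(C2H4)2]2 and a chiral diene ligand gives the saturated (S)-configured ketone F4; kinetic silylation on the methylene side (LiN(iPr)2, Me3SiCl) gives silyl enol ether F5; Saegusa–Ito dehydrogenation with Pd(OAc)2 returns to the route at 9.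

3. Step 13. Base-mediated aldol or retro-Michael reactions of the triketone may outrun the palladium enolate coupling. Fallback: carry out the arylation one oxidation level earlier, where only one ring ketone is present. Starting from 16, the same palladium conditions should give the arylated silyl ether F6; HF·pyridine gives the arylated carbinol F7; Dess–Martin oxidation returns to the route at 19.

**Further compounds**

F1 | step 7 | 9-[2-(2-methyl-1,3-dioxolan-2-yl)ethyl]-1,4-dioxaspiro[4.5]dec-6-en-8-one (racemic) | CC1(CCC2CC3(OCCO3)C=CC2=O)OCCO1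
F2 | step 7 | trimethylsilyl dienol ether of F1 | CC1(CCC2=C(O[Si](C)(C)C)C=CC3(C2)OCCO3)OCCO1
F3 | step 6 | (7E)-7-(2-bromo-3,6-dimethoxybenzylidene)-1,4-dioxaspiro[4.5]decan-8-one | O=C1CCC2(OCCO2)C/C1=C\c1c(OC)ccc(OC)c1Br
F4 | step 6 | 7-[(1S)-1-(2-bromo-3,6-dimethoxyphenyl)prop-2-en-1-yl]-1,4-dioxaspiro[4.5]decan-8-one | O=C1CCC2(OCCO2)CC1[C@H](C=C)c1c(OC)ccc(OC)c1Br
F5 | step 6 | trimethylsilyl enol ether of F4 on the methylene side | C[Si](C)(C)OC1=CCC2(OCCO2)CC1[C@H](C=C)c1c(OC)ccc(OC)c1Br
F6 | step 13 | cis-fused indane silyl ether (19 with C7 as CH–OSi(tBu)Me2) | CC(=O)[C@H]1C[C@@]23C(O[Si](C)(C)C(C)(C)C)[C@@H]1CC(=O)[C@@H]2c1c(OC)ccc(OC)c1[C@H]3C=C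
F7 | step 13 | cis-fused indane carbinol (19 with C7 as CH–OH) | CC(=O)[C@H]1C[C@@]23C(O)[C@@H]1CC(=O)[C@@H]2c1c(OC)ccc(OC)c1[C@H]3C=C
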